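**Strategy.** The target is treated as an indane (C1 bears the benzodioxanyl group, C2 the isopropylidene, C3 is the ring CH2; ring A is the indane benzo ring, ring B that of the benzodioxane). Because C2 has only three partners (C1, C3 and the exocyclic CMe2 carbon), it can be delivered together with the isopropylidene group as 1-bromo-1-lithio-2-methylpropene. In a single flask this carbenoid binds to a C1 boronic ester, C1 moves from boron to carbon with retention (C1–C2), and palladium then links the resulting alkenylboron to a benzylic chloride (C2–C3), closing the cyclopentane. The precursor is therefore an (R)-diarylmethyl pinacol boronate carrying an ortho CH2Cl on ring A.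

Key step: step 15

Assumption: the nickel-catalysed C–O borylation of step 13 is taken to run with net retention at C1 (ester-directed oxidative addition in a non-coordinating solvent), so the (R)-carbinol is prepared; should inversion operate, the mirror-image ruthenium catalyst in step 11 would be used instead.

Remark: ring A is built from 2-bromo-4-hydroxybenzaldehyde, whose formyl carbon becomes C3; a 2-bromo-6-hydroxybenzaldehyde-type ring A would have no carbon at the position that must carry the CH2Cl group.

Abbreviation in names: ArB = (3S)-7-methyl-3-{2-[(triethylsilyl)oxy]propan-2-yl}-2,3-dihydro-1,4-benzodioxin-5-yl (ring B with its dioxane ring and silyl-protected side chain).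

**Route**

Step 1
Reactants: 1 3-methylbut-2-en-1-ol
Product: 3 [(2R)-3,3-dimethyloxiran-2-yl]methyl 4-methylbenzenesulfonate, via epoxy alcohol 2 (not isolated)
Conditions: Ti(OiPr)4 (5 mol %), D-(−)-diisopropyl tartrate (7 mol %), t-BuOOH, 4 Å MS, CH2Cl2, −20 °C; then P(OMe)3; then TsCl, Et3N, DMAP (cat.), −10 °C
Reagents that add atoms: tert-butyl hydroperoxide, CC(C)(C)OO; 4-methylbenzenesulfonyl chloride, Cc1ccc(cc1)S(Cl)(=O)=O
Why: Katsuki–Sharpless asymmetric epoxidation of an allylic alcohol, in which the D-(−)-tartrate ligand sends oxygen to the alkene face that gives the (2R)-epoxy alcohol, followed by sulfonylation in the same flask so that the volatile, water-soluble glycidol need not be isolated.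

Step 2
Reactants: 4 2-hydroxy-3-methoxy-5-methylbenzaldehyde
Product: 5 2,3-dihydroxy-5-methylbenzaldehyde
Conditions: BBr3, CH2Cl2, −78 to 20 °C; then H2O
Reagents that add atoms: none
Why: Lewis-acid cleavage of an aryl methyl ether (BBr3 demethylation), which leaves the aldehyde and the ring methyl group untouched.

Step 3
Reactants: 5 2,3-dihydroxy-5-methylbenzaldehyde; 3 (R)-epoxy tosylate
Product: 7 (3S)-3-(2-hydroxypropan-2-yl)-7-methyl-2,3-dihydro-1,4-benzodioxine-5-carbaldehyde, via glycidyl ether 6 (not isolated)
Conditions: NaH (2.2 equiv), DMSO, 20 °C; then 3, 20 °C; then 60 °C; then H2O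
Reagents that add atoms: none
Why: Williamson alkylation of the catechol dianion should occur at the more nucleophilic 3-oxide (the 2-oxide is stabilised by the ortho formyl group), after which the remaining phenoxide opens the epoxide by 6-exo SN2 attack at its secondary carbon with inversion, turning the (R)-epoxide carbon into the (S)-centre of the benzodioxane.

Step 4
Reactants: 7 benzodioxane aldehyde with free tertiary alcohol
Product: 8 (3S)-7-methyl-3-{2-[(triethylsilyl)oxy]propan-2-yl}-2,3-dihydro-1,4-benzodioxine-5-carbaldehyde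
Conditions: TESOTf, 2,6-lutidine, CH2Cl2, −78 to 0 °C
Reagents that add atoms: triethylsilyl trifluoromethanesulfonate, CC[Si](CC)(CC)OS(=O)(=O)C(F)(F)F
Why: Silylation of a tertiary alcohol with a silyl triflate and a hindered base, which masks the only acidic proton before the organolithium steps and later falls off together with the acetonide.

Step 5
Reactants: 9 2-bromo-4-hydroxybenzaldehyde
Product: 10 2-bromo-4-(oxan-2-yloxy)benzaldehyde
Conditions: 3,4-dihydro-2H-pyran, PPTS (cat.), CH2Cl2, 20 °C
Reagents that add atoms: 3,4-dihydro-2H-pyran, C1CCOC=C1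
Why: Acid-catalysed addition of the phenol to the enol ether (tetrahydropyranylation) gives an acetal that survives base, acidifies the neighbouring ring C–H for metalation and can later be exchanged under the acetonide-forming conditions.

Step 6
Reactants: 10 THP-protected bromo aldehyde
Product: 11 1-[2-bromo-4-(oxan-2-yloxy)phenyl]-N,N-dimethylmethanamine
Conditions: Me2NH (2 M in THF), NaBH(OAc)3, ClCH2CH2Cl, 20 °C
Reagents that add atoms: dimethylamine, CNC
Why: Reductive amination with a triacetoxyborohydride turns the formyl carbon into the future C3 bearing a dimethylamino group, a base- and organolithium-stable precursor of the benzylic chloride.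

Step 7
Reactants: 11 bromo benzylamine
Product: 13 {2-bromo-3-[(dimethylamino)methyl]-6-(oxan-2-yloxy)phenyl}methanol, via aldehyde 12 (not isolated)
Conditions: LiN(iPr)2, THF, −78 °C; then DMF, −78 °C; then MeOH, NaBH4, −78 to 0 °C
Reagents that add atoms: N,N-dimethylformamide, CN(C)C=O
Why: Deprotonative ortho-lithiation by the amide base at the most acidic ring position (flanked by bromine and the acetal oxygen), Bouveault-type formylation with DMF and borohydride reduction in the same flask install the C7 carbon at the alcohol oxidation level.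

Step 8
Reactants: 13 bromo benzyl alcohol
Product: 15 1-(5-bromo-2,2-dimethyl-4H-1,3-benzodioxin-6-yl)-N,N-dimethylmethanamine, via phenol diol 14 (not isolated)
Conditions: 2,2-dimethoxypropane, MeOH (2 equiv), TsOH·H2O (1.2 equiv), acetone, 20 °C
Reagents that add atoms: 2,2-dimethoxypropane, COC(C)(C)OC
Why: Acid-catalysed transacetalisation passes the THP group to methanol and captures the liberated salicyl alcohol as its isopropylidene acetal, the acid being used in slight excess over the amine.

Step 9
Reactants: 15 ring A bromide; 8 ring B aldehyde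
Product: 17 diaryl carbinol (both C1 epimers), via aryllithium 16 (not isolated)
Conditions: n-BuLi, THF, −78 °C; then 8, −78 to −20 °C; then H2O
Reagents that add atoms: none
Why: Bromine–lithium exchange gives an aryllithium held by the neighbouring amine and acetal oxygen, which adds to the non-enolisable aldehyde (1,2-addition) to form the C1–ring B bond, stereocontrol being unnecessary because C1 is oxidised next.

Step 10
Reactants: 17 diaryl carbinol
Product: 18 diaryl ketone
Conditions: Dess–Martin periodinane, CH2Cl2, 0 to 20 °C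
Reagents that add atoms: none
Why: Dess–Martin oxidation of a secondary benzylic alcohol proceeds under near-neutral conditions that spare the silyl ether, the acetonide and the tertiary amine.

Step 11
Reactants: 18 diaryl ketone
Product: 19 (R)-diaryl carbinol
Conditions: RuCl[(R,R)-TsDPEN](p-cymene) (2 mol %), HCO2H/Et3N (5:2), DMF, 40 °C
Reagents that add atoms: none
Why: Noyori–Ikariya asymmetric transfer hydrogenation, in which the 2,6-disubstituted ring A is twisted out of the carbonyl plane and acts as the non-conjugated substituent while coplanar ring B lies against the p-cymene ligand, so the (R,R)-catalyst should deliver hydride to the face that gives (R)-C1, the two possible epimers being diastereomers and hence easy to assay.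

Step 12
Reactants: 19 (R)-diaryl carbinol
Product: 20 (R)-diarylmethyl pivalate
Conditions: NaH, THF, 0 °C; then PivCl, 0 to 20 °C
Reagents that add atoms: pivaloyl chloride, CC(C)(C)C(Cl)=O
Why: O-acylation of the sodium alkoxide of a hindered secondary alcohol breaks no bond at C1, so the configuration is kept, and it outruns any N-acylation of the tertiary amine.

Step 13
Reactants: 20 (R)-diarylmethyl pivalate
Product: 21 (R)-diarylmethyl pinacol boronate with CH2NMe2 on ring A
Conditions: Ni(cod)2 (10 mol %), PCy3 (20 mol %), B2pin2, NaOMe, toluene, 60 °C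
Reagents that add atoms: bis(pinacolato)diboron, CC1(C)OB(OC1(C)C)B1OC(C)(C)C(C)(C)O1
Why: Nickel-catalysed Miyaura-type borylation of a doubly benzylic C–O electrophile, in which ester-directed oxidative addition of zerovalent nickel on the face of the leaving group, boryl transfer from methoxide-activated B2pin2 and C–B reductive elimination should replace oxygen by boron with net retention and so give (R)-C1–B.

Step 14
Reactants: 21 amino boronate
Product: 22 (R)-diarylmethyl pinacol boronate with CH2Cl on ring A
Conditions: ClCO2Et, THF, 0 to 40 °C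
Reagents that add atoms: ethyl chloroformate, CCOC(Cl)=O
Why: Chloroformate dealkylation of a tertiary benzylamine (von Braun-type), in which N-acylation is followed by chloride attack at the benzylic carbon, delivers the benzylic chloride under neutral conditions that leave the C–B bond, the silyl ether and the acetonide alone.

Step 15
Reactants: 22 chloromethyl boronate; 23 1,1-dibromo-2-methylprop-1-ene
Product: 27 protected (1R)-2-isopropylidene-1-arylindane, via carbenoid 24 (not isolated), via lithium boronate 25 (not isolated), via alkenylboronate 26 (not isolated)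
Conditions: 23, n-BuLi, THF/Et2O/pentane (4:1:1), −110 °C; then 22, −110 to 20 °C; then PdCl2(dppf) (5 mol %), K3PO4 (aq), 65 °C
Reagents that add atoms: none
Why: Bromine–lithium exchange converts 23 into carbenoid 24, which adds to the vacant boron orbital of 22, and in the tetracoordinate complex 25 the C1–B bond shifts to the carbenoid carbon anti to the departing bromide (Matteson-type 1,2-metalate rearrangement of a boronic ester with a 1-halo-1-lithioalkene) to give alkenylboronate 26. Zerovalent palladium formed from PdCl2(dppf) then inserts into the benzylic C3–Cl bond, base-assisted transmetalation moves C2 from boron to palladium, and reductive elimination forges C2–C3 (intramolecular Suzuki–Miyaura coupling of an alkenylboron with a benzyl chloride). The cyclopentane is closed in this last event by C–C reductive elimination from a six-membered palladacycle, a 5-exo-type closure that leaves the alkene exocyclic. The C1 stereocentre is transferred, not created: the migrating carbon keeps its configuration (substrate control by the (R)-boronate), and C1 never passes through a free carbanion, radical or carbocation. The step needs the organolithium to choose boron over the CH2Cl group and the coupling to stay intramolecular; the Lewis-acidic boron, the pre-formation of 24 at −110 °C so that no butyllithium meets 22, and the ortho position of CH2Cl should secure this, and because both substituents on the far alkene carbon are methyl no E/Z isomers can arise.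

Step 16
Reactants: 27 protected indane
Product: 28 triol (phenol, benzylic alcohol, tertiary alcohol)
Conditions: 1 M HCl (aq)/THF (1:4), 0 to 20 °C
Reagents that add atoms: none
Why: Mild aqueous-acid hydrolysis removes the isopropylidene acetal and the triethylsilyl ether in one operation, under conditions too weak to protonate the tetrasubstituted exocyclic alkene.

Step 17
Reactants: 28 triol
Product: 29 diaporindene G
Conditions: MnO2, CH2Cl2, 20 °C
Reagents that add atoms: none
Why: MnO2 oxidises only the benzylic (salicyl) alcohol to the aldehyde, leaving the phenol, the tertiary alcohol, the alkene and the C1–H bond untouched.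

**Compound list**

1 | 3-methylbut-2-en-1-ol | CC(C)=CCO | starting material
2 | [(2R)-3,3-dimethyloxiran-2-yl]methanol | OC[C@H]1OC1(C)C | intermediate
3 | [(2R)-3,3-dimethyloxiran-2-yl]methyl 4-methylbenzenesulfonate | Cc1ccc(cc1)S(=O)(=O)OC[C@H]1OC1(C)C | intermediate
4 | 2-hydroxy-3-methoxy-5-methylbenzaldehyde | COc1cc(C)cc(C=O)c1O | starting material
5 | 2,3-dihydroxy-5-methylbenzaldehyde | O=Cc1cc(C)cc(O)c1O | intermediate
6 | 3-{[(2R)-3,3-dimethyloxiran-2-yl]methoxy}-2-hydroxy-5-methylbenzaldehyde (present as its sodium phenoxide) | O=Cc1cc(C)cc(OC[C@H]2OC2(C)C)c1O | intermediate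
7 | (3S)-3-(2-hydroxypropan-2-yl)-7-methyl-2,3-dihydro-1,4-benzodioxine-5-carbaldehyde | O=Cc1cc(C)cc2c1O[C@H](C(C)(C)O)CO2 | intermediate
8 | (3S)-7-methyl-3-{2-[(triethylsilyl)oxy]propan-2-yl}-2,3-dihydro-1,4-benzodioxine-5-carbaldehyde (ArB–CHO) | O=Cc1cc(C)cc2c1O[C@H](C(C)(C)O[Si](CC)(CC)CC)CO2 | intermediate
9 | 2-bromo-4-hydroxybenzaldehyde | O=Cc1ccc(O)cc1Br | starting material
10 | 2-bromo-4-(oxan-2-yloxy)benzaldehyde (racemic at the acetal carbon) | O=Cc1ccc(OC2CCCCO2)cc1Br | intermediate
11 | 1-[2-bromo-4-(oxan-2-yloxy)phenyl]-N,N-dimethylmethanamine | CN(C)Cc1ccc(OC2CCCCO2)cc1Br | intermediate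
12 | 2-bromo-3-[(dimethylamino)methyl]-6-(oxan-2-yloxy)benzaldehyde | CN(C)Cc1ccc(OC2CCCCO2)c(C=O)c1Br | intermediate
13 | {2-bromo-3-[(dimethylamino)methyl]-6-(oxan-2-yloxy)phenyl}methanol | CN(C)Cc1ccc(OC2CCCCO2)c(CO)c1Br | intermediate
14 | 3-bromo-4-[(dimethylamino)methyl]-2-(hydroxymethyl)phenol | CN(C)Cc1ccc(O)c(CO)c1Br | intermediate
15 | 1-(5-bromo-2,2-dimethyl-4H-1,3-benzodioxin-6-yl)-N,N-dimethylmethanamine | CN(C)Cc1ccc2OC(C)(C)OCc2c1Br | intermediate
16 | {6-[(dimethylamino)methyl]-2,2-dimethyl-4H-1,3-benzodioxin-5-yl}lithium | CN(C)Cc1ccc2OC(C)(C)OCc2c1[Li] | intermediate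
17 | {6-[(dimethylamino)methyl]-2,2-dimethyl-4H-1,3-benzodioxin-5-yl}(ArB)methanol, both C1 epimers | CN(C)Cc1ccc2OC(C)(C)OCc2c1C(O)c1cc(C)cc2c1O[C@H](C(C)(C)O[Si](CC)(CC)CC)CO2 | intermediate
18 | {6-[(dimethylamino)methyl]-2,2-dimethyl-4H-1,3-benzodioxin-5-yl}(ArB)methanone | CN(C)Cc1ccc2OC(C)(C)OCc2c1C(=O)c1cc(C)cc2c1O[C@H](C(C)(C)O[Si](CC)(CC)CC)CO2 | intermediate
19 | (R)-{6-[(dimethylamino)methyl]-2,2-dimethyl-4H-1,3-benzodioxin-5-yl}(ArB)methanol | CN(C)Cc1ccc2OC(C)(C)OCc2c1[C@@H](O)c1cc(C)cc2c1O[C@H](C(C)(C)O[Si](CC)(CC)CC)CO2 | intermediate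
20 | (R)-{6-[(dimethylamino)methyl]-2,2-dimethyl-4H-1,3-benzodioxin-5-yl}(ArB)methyl 2,2-dimethylpropanoate | CN(C)Cc1ccc2OC(C)(C)OCc2c1[C@@H](OC(=O)C(C)(C)C)c1cc(C)cc2c1O[C@H](C(C)(C)O[Si](CC)(CC)CC)CO2 | intermediate
21 | 2-[(R)-{6-[(dimethylamino)methyl]-2,2-dimethyl-4H-1,3-benzodioxin-5-yl}(ArB)methyl]-4,4,5,5-tetramethyl-1,3,2-dioxaborolane | CN(C)Cc1ccc2OC(C)(C)OCc2c1[C@@H](B1OC(C)(C)C(C)(C)O1)c1cc(C)cc2c1O[C@H](C(C)(C)O[Si](CC)(CC)CC)CO2 | intermediate
22 | 2-[(R)-[6-(chloromethyl)-2,2-dimethyl-4H-1,3-benzodioxin-5-yl](ArB)methyl]-4,4,5,5-tetramethyl-1,3,2-dioxaborolane | ClCc1ccc2OC(C)(C)OCc2c1[C@@H](B1OC(C)(C)C(C)(C)O1)c1cc(C)cc2c1O[C@H](C(C)(C)O[Si](CC)(CC)CC)CO2 | intermediate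
23 | 1,1-dibromo-2-methylprop-1-ene | CC(C)=C(Br)Br | starting material
24 | (1-bromo-2-methylprop-1-en-1-yl)lithium | CC(C)=C([Li])Br | intermediate
25 | lithium (1-bromo-2-methylprop-1-en-1-yl){(R)-[6-(chloromethyl)-2,2-dimethyl-4H-1,3-benzodioxin-5-yl](ArB)methyl}(pinacolato)borate | [Li+].ClCc1ccc2OC(C)(C)OCc2c1[C@@H]([B-]1(OC(C)(C)C(C)(C)O1)C(Br)=C(C)C)c1cc(C)cc2c1O[C@H](C(C)(C)O[Si](CC)(CC)CC)CO2 | intermediate
26 | 2-{(1R)-1-[6-(chloromethyl)-2,2-dimethyl-4H-1,3-benzodioxin-5-yl]-3-methyl-1-(ArB)but-2-en-2-yl}-4,4,5,5-tetramethyl-1,3,2-dioxaborolane | ClCc1ccc2OC(C)(C)OCc2c1[C@@H](C(=C(C)C)B1OC(C)(C)C(C)(C)O1)c1cc(C)cc2c1O[C@H](C(C)(C)O[Si](CC)(CC)CC)CO2 | intermediate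
27 | (1R)-1-(ArB)-2-(propan-2-ylidene)indane in which the C6 oxygen and the C7 CH2O group are joined as an isopropylidene acetal (2,2-dimethyl-1,3-dioxine ring fused across C6–C7) | CC(C)=C1Cc2ccc3OC(C)(C)OCc3c2[C@@H]1c1cc(C)cc2c1O[C@H](C(C)(C)O[Si](CC)(CC)CC)CO2 | intermediate
28 | 2-{(3S)-5-[(1R)-6-hydroxy-7-(hydroxymethyl)-2-(propan-2-ylidene)-2,3-dihydro-1H-inden-1-yl]-7-methyl-2,3-dihydro-1,4-benzodioxin-3-yl}propan-2-ol | CC(C)=C1Cc2ccc(O)c(CO)c2[C@@H]1c1cc(C)cc2c1O[C@H](C(C)(C)O)CO2 | intermediate
29 | diaporindene G, (1R)-6-hydroxy-1-[(3S)-3-(2-hydroxypropan-2-yl)-7-methyl-2,3-dihydro-1,4-benzodioxin-5-yl]-2-(propan-2-ylidene)-2,3-dihydro-1H-indene-7-carbaldehyde (indane numbering of this proposal) | CC(C)=C1Cc2ccc(O)c(C=O)c2[C@@H]1c1cc(C)cc2c1O[C@H](C(C)(C)O)CO2 | target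

**Step count and risk**

Total step count: 17. Longest linear sequence: 13 steps (steps 5–8, then 9–17, from 2-bromo-4-hydroxybenzaldehyde).

Steps most likely to fail:

Step 15. The crowded boronate complex may dissociate again before C1 shifts, the lithium reagents may alkylate at the benzylic chloride, or the hindered alkenylboron may lose boron by protonolysis faster than it transmetalates. Fallback: the two bond formations are separated and the electrophile is kept out of the organolithium stage. Setting out from amine boronate 21, the same carbenoid homologation should give the amino alkenylboronate F1, which is isolated. Ethyl chloroformate then converts F1 into chloride 26, now handled as an isolated compound. The ring is closed in a separate Suzuki–Miyaura reaction (Pd(OAc)2, SPhos, aqueous K3PO4), and the route is rejoined at 27.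

Step 13. Zerovalent nickel may fail to insert into the crowded C–O bond, the neighbouring amine may alkylate at C1, or the diarylmethyl–nickel species may ionise or homolyse and scramble C1. Fallback: the C1–B centre is built by a 1,2-metalate shift instead of C–O substitution, setting out from aldehyde 8 and bromide 15.
- NaBH4 reduces 8 to the benzylic alcohol F2, and iPr2NCOCl/NaH gives its N,N-diisopropylcarbamate F3.
- Bromide 15 is converted with n-BuLi and then 2-isopropoxy-4,4,5,5-tetramethyl-1,3,2-dioxaborolane into the ring A pinacol boronate F4.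
- F3 is deprotonated at its benzylic CH2 with s-BuLi and a chiral diamine (sparteine type, enantiomer chosen for the configuration shown) at −78 °C to the lithiated carbamate F5.
- F5 is trapped by F4 with retention to give the boronate complex F6; warming with MgBr2 should induce the anti shift of the ring A aryl group with loss of the carbamate.
- This delivers 21, where the route is rejoined at step 14. Any C1 epimer is a diastereomer and can be removed by chromatography.
- The dimethylamino group of F4 may coordinate to boron and slow the capture, which is the weak point of this alternative.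

Step 11. Hydride transfer to the tri-ortho-substituted ketone may be too slow, or face discrimination poor if ring B does not lie cleanly in the carbonyl plane. Fallback: classical resolution replaces asymmetric catalysis. Setting out from the epimeric carbinols 17 (steps 10 and 11 are skipped), the sodium alkoxides are acylated with (1S)-camphanic chloride to give two diastereomeric esters, the (R)-C1 camphanate F7 and the (S)-C1 camphanate F8. These are separated by chromatography or crystallisation. Saponification of F7 with LiOH returns the route at 19. F8 is recycled by saponification, oxidation to 18 and NaBH4 reduction back to 17.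

Further compounds
F1 | step 15 | 2-[(1R)-1-{6-[(dimethylamino)methyl]-2,2-dimethyl-4H-1,3-benzodioxin-5-yl}-3-methyl-1-(ArB)but-2-en-2-yl]-4,4,5,5-tetramethyl-1,3,2-dioxaborolane | CN(C)Cc1ccc2OC(C)(C)OCc2c1[C@@H](C(=C(C)C)B1OC(C)(C)C(C)(C)O1)c1cc(C)cc2c1O[C@H](C(C)(C)O[Si](CC)(CC)CC)CO2
F2 | step 13 | [(3S)-7-methyl-3-{2-[(triethylsilyl)oxy]propan-2-yl}-2,3-dihydro-1,4-benzodioxin-5-yl]methanol | OCc1cc(C)cc2c1O[C@H](C(C)(C)O[Si](CC)(CC)CC)CO2
F3 | step 13 | (ArB)methyl N,N-di(propan-2-yl)carbamate | CC(C)N(C(C)C)C(=O)OCc1cc(C)cc2c1O[C@H](C(C)(C)O[Si](CC)(CC)CC)CO2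
F4 | step 13 | 1-[2,2-dimethyl-5-(4,4,5,5-tetramethyl-1,3,2-dioxaborolan-2-yl)-4H-1,3-benzodioxin-6-yl]-N,N-dimethylmethanamine | CN(C)Cc1ccc2OC(C)(C)OCc2c1B1OC(C)(C)C(C)(C)O1
F5 | step 13 | [(R)-(ArB){[di(propan-2-yl)carbamoyl]oxy}methyl]lithium | CC(C)N(C(C)C)C(=O)O[C@H]([Li])c1cc(C)cc2c1O[C@H](C(C)(C)O[Si](CC)(CC)CC)CO2
F6 | step 13 | lithium [(R)-(ArB){[di(propan-2-yl)carbamoyl]oxy}methyl]{6-[(dimethylamino)methyl]-2,2-dimethyl-4H-1,3-benzodioxin-5-yl}(pinacolato)borate | [Li+].CC(C)N(C(C)C)C(=O)O[C@H]([B-]1(OC(C)(C)C(C)(C)O1)c1c(CN(C)C)ccc2OC(C)(C)OCc12)c1cc(C)cc2c1O[C@H](C(C)(C)O[Si](CC)(CC)CC)CO2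
F7 | step 11 | (R)-{6-[(dimethylamino)methyl]-2,2-dimethyl-4H-1,3-benzodioxin-5-yl}(ArB)methyl (1S,4R)-camphanate | CN(C)Cc1ccc2OC(C)(C)OCc2c1[C@@H](OC(=O)[C@@]12CC[C@@](C)(C(=O)O1)C2(C)C)c1cc(C)cc2c1O[C@H](C(C)(C)O[Si](CC)(CC)CC)CO2
F8 | step 11 | (S)-{6-[(dimethylamino)methyl]-2,2-dimethyl-4H-1,3-benzodioxin-5-yl}(ArB)methyl (1S,4R)-camphanate | CN(C)Cc1ccc2OC(C)(C)OCc2c1[C@H](OC(=O)[C@@]12CC[C@@](C)(C(=O)O1)C2(C)C)c1cc(C)cc2c1O[C@H](C(C)(C)O[Si](CC)(CC)CC)CO2
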